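Nothing leaves a closed flask, so the charge must stay accounted for. Yet in the violet run at 6.00 h, starting material and target together made only 25.8 %, so I took the missing 74.2 % to be something unread, formed beside target.

| setting | violet | ochre | flask |
|---|---|---|---|
| starting material | 0.13 M | 0.30 M | 0.20 M |
| remark | run made earlier | run made earlier |  |
| time |  |  | 30 h |

| run | time / h | target / % | crystals / % | starting material / % |
|---|---|---|---|---|
| violet | 2.00 | 21.7 | 12.4 | 26.7 |
| violet | 3.00 | 22.5 | 16.7 | 19.1 |
| violet | 4.00 | 22.0 | 16.5 | 12.0 |
| violet | 6.00 | 21.9 | 18.8 | 3.9 |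
| violet | 10.0 | 20.7 | 18.2 | 4.7 |
| violet | 15.0 | 18.4 | 16.2 | 3.5 |
| violet | 25.0 | 16.4 | 14.6 | 3.4 |
| ochre | 3.00 | 24.1 | 18.1 | 17.3 |
| ochre | 6.00 | 22.8 | 19.2 | 5.5 |
| ochre | 10.0 | 24.3 | 19.6 | 3.0 |
| ochre | 15.0 | 24.2 | 22.4 | 2.8 |
| ochre | 20.0 | 25.6 | 23.4 | 3.2 |
| ochre | 25.0 | 24.4 | 24.4 | 1.5 |

(scatter of a reading: 1 percentage point)

- amounts and yields of target count crystals too
- given per volume of solution although it is solid: crystals

* amount of target and crystals together at 30 h, in percent of the starting material charged
* concentration of target in solution at 30 h, in percent of saturation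

I ran the violet flask slowly in my head. At 2.00 h in the violet run, starting material had fallen to 26.7 %, and target already stood at 21.7 %, of which 12.4 % was crystals. By 6.00 h in the violet run, starting material was down to 3.9 % and then stayed near there, while crystals made up 18.8 % of the 21.9 % target. After that, I watched the slow change in target.

I called this the drain: the rate, per volume of flask, at which target with crystals falls once starting material has stopped falling. I read it over the same hours in both runs, so each value carries the scatter, and I assumed a straight line in charge between them: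

violet, 10.0 h to 25.0 h: 0.373 mM h⁻¹
ochre, 10.0 h to 25.0 h: −0.0200 mM h⁻¹
flask, at its charge: 0.211 mM h⁻¹

The same line through the readings at 10.0 h put the flask at 22.2 % then, so my reckoning for 30 h was 20.1 %.

The forecast gave 20.3 % (17.8 % to 23 %) and 100 % of saturation (88 % to 115 %), saying “the solution stays essentially saturated”.

The flask gave 20.4 % and 86.4 %.

    starting material ⇌ target (K = 0.400, k = 1.13 h⁻¹)
    starting material ⇌ isomer of the product (K = 28.6, k = 0.498 h⁻¹)
    target ⇌ isomer of the product (k = 0.0546 h⁻¹)
    crystals ⇌ target, rate k4*(cs4 - [target]) while solid is left; crystals form when [target] > cs4 (solubility = 2.70 mM, k = 0.475 h⁻¹)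

The unread substance was the isomer of the product, the thermodynamic product, at 76.8 % in the flask at 30 h. The flask had not come to rest: crystals stood at 19.2 % with the solution at 86.4 % of saturation. Carrying the drain onward from the 20.4 % at 30 h to the same flask read at 3.0 d gave 16.0 %, and at 3.0 d that flask held 17.1 %. Left ten times as long, the flask lost on average 0.103 mM h⁻¹, about half the drain, and at 300 h it held crystals at 5.22 %, target with crystals at 6.51 % and isomer of the product at 90.3 %.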